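## Structural features

The target is a flavonol, a 2-aryl-4H-chromen-4-one. Benzo ring A is fused to pyranone ring C along C4a–C8a, and aryl ring B is attached to C2 by a single bond. There is no stereocentre, so the problem is one of telling five peripheral oxygens apart. O7 and O4' are methyl ethers, O5 (hydrogen-bonded to the C4 carbonyl) and O3' are free phenols, and the enolic O3 carries a sulfate monoester. The sulfate is the fragile group: acid solvolyses it, it makes its carrier ionic and awkward to purify, and its free-acid form catalyses its own hydrolysis. It must therefore go on last and be handled as a salt. The real difficulty is to reach a flavonol in which O3 alone is free, O7 is methylated, and O5 and O3' carry masks that leave under conditions a sulfate anion tolerates. The key step exploits ring A: C4a, C6, C8 and O1, O5, O7 map onto the three equivalent carbons and three equivalent oxygens of a threefold-symmetric triol, so forming C4–C4a and O1–C2 on that triol can give only one constitutional isomer. O3 arrives on the α-carbon of the three-carbon partner already as a benzyl ether, distinct from every phenol, and the O4'-methyl/O3'-H pattern arrives intact from isovanillic acid.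

## Logic of the disconnections

**16 to 14.** The O3–S bond and the two acetyl C–O bonds of 16 are cut, through 15. The sulfate goes on last because nothing after it may involve acid or heat. In 14 the only free hydroxyl is O3, so sulfation needs no selectivity. The forward demand is that the masks on O5 and O3' leave under base, which a sulfate anion survives; acetates meet it, and the two operations can share one flask.

**14 to 13.** The O3–CH2Ph bond is cut. The benzyl ether is the one group on the periphery removable by hydrogenolysis, so O3 is unveiled alone. The forward step must spare two aryl acetates and the C2=C3 bond.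

**13 to 12.** The acetyl C–O bonds at O5 and O3' are cut. This costs one step but removes all doubt at the sulfation. A benzyl ether on O3' was rejected because it would fall together with the O3 benzyl ether and leave two hydroxyls of similar acidity to be sulfated selectively.

**12 to 11.** The O7–CH3 bond is cut. This restores the symmetric ring A oxygen pattern needed for the annulation. The forward step must methylate O7 in the presence of O3'-H and O5-H; it relies on the acidity order 7-OH > 3'-OH > 5-OH and on a base too weak to ionise the latter two.

**11 to 7 + 8.** C4–C4a and O1–C2 are cut, through 10 and 9. This takes ring C apart into a symmetric triol and a three-carbon unit that already carries ring B and the protected O3, the largest simplification in the route. The forward step must C-acylate rather than O-acylate, must give a chromone rather than a coumarin, and must leave the benzyl ether intact at high temperature.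

**7 to 3 + 4.** The bond between the aroyl carbon and the α-carbon is cut, through 6 and 5. Both halves are then one-ring or acyclic commodity-type compounds. The forward crossed Claisen acylation needs the phenol of the acid masked by a group that is not itself an acyl donor. An aryl acetate would be attacked by the enolate, so a silyl ether is used and removed by fluoride in the same flask.

**3 to 1.** The O–Si bond is cut, through 2, back to the commercial hydroxy acid.

## Other disconnections considered

**Alternative 1:** carbonylative assembly of the open diketone.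
- **Cut:** C4a–C4 and C3–C4, with C4 supplied by carbon monoxide, leaving aryl iodide A2 and α-(methoxymethoxy) ketone A3. Ring C is closed afterwards.
- **Forward key step:** zerovalent palladium from Pd(dba)2 and a wide-bite-angle bisphosphine would add oxidatively to A2, insert CO, and pass the aroyl group to the enolate of A3 to give diketone A1. Acid would then remove the three methoxymethyl groups and cyclodehydrate to the 3'-O-benzyl flavonol A4, which needs only O3 sulfation and hydrogenolysis.
- **In its favour:** O7 is methylated and O3' benzylated from the outset, so neither a selective methylation nor an acetate shuffle is needed. On this point it is better than the chosen plan. It runs below about 100 °C rather than at 240 °C, also better. A2 has two equivalent ortho oxygens, so ring closure is as free of regiochemical questions as in the chosen plan, an equal point.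
- **Against it here:** A2 is electron-rich and substituted at both ortho positions, and the enolate is secondary and α-alkoxylated, so direct α-arylation without CO uptake and simple reduction of the iodide are plausible competitors. Product A1 is more acidic than A3 and can sequester base and metal. Toxic CO must be handled. The acid step releases formaldehyde equivalents next to a phloroglucinol-type ring, which invites C-hydroxymethylation.
- **Comparison:** both fragments must be made (about two steps for A2 and three to four for A3), giving roughly ten steps against seven. The chosen plan needs no metal and no gas and makes both ring C bonds in one operation from bought materials, but it pays with harsher heating and three protecting-group steps.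

**Alternative 2:** aryne insertion, then dehydrogenation.
- **Cut:** O1–C8a, C4a–C4 and O1–C2, leaving silylaryl triflate A6 and α-(methoxymethoxy)cinnamic acid A7.
- **Forward key step:** CsF would release the aryne from A6. The carboxylate oxygen of A7 would add at the aryne carbon remote from the benzyloxy group, the resulting aryl anion would attack the carboxyl carbon (net insertion into the C–O bond), and the freed phenoxide would close ring C by 6-endo-trig oxa-Michael addition to give trans flavanone A5. Dehydrogenation, removal of the methoxymethyl group, sulfation and double hydrogenolysis would follow.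
- **In its favour:** room-temperature, fluoride-only conditions. The inductive effect of the 3-alkoxy group on the aryne is a reliable regiochemical control. The oxygen pattern of A5 is ideal: O7 methylated, O5 and O3' benzylated, O3 under an orthogonal acetal. On mildness and on protecting-group logic it is better than the chosen plan.
- **Against it here:** the acceptor in A7 is a trisubstituted, α-alkoxy-donated enone, so the oxa-Michael step is the weak link, and protonation of the aryl anion before acyl transfer would give a simple aryl ester. The two stereocentres of A5 are made only to be destroyed, at the cost of an extra oxidation. A6 needs about five steps, including a desymmetrising monobenzylation of a resorcinol.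
- **Comparison:** about twelve steps with a longest line of eight or nine, against seven. The chosen plan forms fewer bonds in its key step (two against three) but reaches the aromatic oxidation level directly and from a symmetric, purchasable ring A.

**Alternative 3:** alkoxymethylene ylide as the C3 linchpin.
- **Cut:** C3–C4 and C2=C3, so that C3 and O3 come from ylide A10, and C4 and C2 are the acyl chloride and aryl ester carbons of salicylate-derived acid chloride A9.
- **Forward key step:** two equivalents of A10 would C-acylate with A9 to an acyl ylide (the second equivalent acting as base). On heating, this would olefinate the neighbouring ester carbonyl intramolecularly, expelling Ph3PO and giving chromone A8. Removal of the silylethyl group, sulfation and hydrogenolysis would finish.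
- **In its favour:** ring C closes under neutral conditions at moderate temperature. O3 arrives under a fluoride- or acid-labile group orthogonal to the benzyl ethers. A8 already has the correct methyl pattern, so the endgame is the shortest of all. On endgame and temperature it is better than the chosen plan.
- **Against it here:** the acyl ylide carbon is fully substituted and bears an alkoxy donor, and ester carbonyls are poor Wittig acceptors, so the ring closure is the doubtful step. The non-stabilised ylide can also attack the aryl ester of A9 intermolecularly. A9 needs a differentiated 2,4,6-trioxygenated benzoic acid, about five steps with desymmetrisation, plus esterification and chloride formation. One equivalent of ylide and one of phosphine oxide are wasted.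
- **Comparison:** about eleven to twelve steps against seven. Like the chosen plan it makes two ring C bonds in one flask and creates no stereocentre, an equal point. The chosen plan avoids any ring A desymmetrisation by starting from the symmetric triol.

Key step: step 3

Assumption: sulfate monoesters 15 and 16 are written as free hydrogen sulfates; in the flask 15 is a pyridinium salt, and 16 would be purified and stored as its potassium salt, the free acid being released by cold cation exchange only when required.

## Route

Step 1
Reactants: 1 isovanillic acid (3-hydroxy-4-methoxybenzoic acid)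
Product: 3 3-[(tert-butyldimethylsilyl)oxy]-4-methoxybenzoic acid, via bis-silylated acid 2 (not isolated)
Conditions: TBSCl (2.3 equiv), imidazole (5 equiv), DMF, rt; then AcOH–THF–H2O (3:1:1), rt
Reagents that add atoms: tert-butyldimethylsilyl chloride, CC(C)(C)[Si](C)(C)Cl
Why: Imidazole-promoted silylation of phenol and acid, then selective hydrolysis of the silyl ester, which aqueous acetic acid cleaves far faster than the aryl silyl ether. Unlike an aryl acetate, the silyl ether is not an acyl donor toward the enolate of step 2.

Step 2
Reactants: 3 3-[(tert-butyldimethylsilyl)oxy]-4-methoxybenzoic acid; 4 ethyl 2-(benzyloxy)acetate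
Product: 7 ethyl 2-(benzyloxy)-3-(3-hydroxy-4-methoxyphenyl)-3-oxopropanoate (racemic), via acyl imidazolide 5 (not isolated), via silyl-protected ketoester 6 (not isolated)
Conditions: 3, CDI (1.1 equiv), THF, rt; added to 4 (3.2 equiv)/LiN(SiMe3)2 (3.2 equiv), THF, −78 to −40 °C; AcOH; then TBAF (1.5 equiv), AcOH, THF, 0 °C
Reagents that add atoms: none
Why: Crossed Claisen condensation (C-acylation of a lithium ester enolate by an acyl imidazolide); the excess enolate absorbs the imidazole N–H and the acidic product, whose enolate resists further acylation. Buffered fluoride then cleaves the aryl silyl ether without touching the benzyl ether or the β-ketoester. The α-centre is enolisable and racemic, which is irrelevant because it becomes sp2 C3.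

Step 3
Reactants: 7 ethyl 2-(benzyloxy)-3-(3-hydroxy-4-methoxyphenyl)-3-oxopropanoate; 8 phloroglucinol (benzene-1,3,5-triol)
Product: 11 3-(benzyloxy)-5,7-dihydroxy-2-(3-hydroxy-4-methoxyphenyl)-4H-chromen-4-one, via aroyl(benzyloxy)ketene 9 (not isolated), via C-acylphloroglucinol diketone 10 (not isolated)
Conditions: 8 (2 equiv, anhydrous), neat melt, N2 stream, 240 °C, about 1.5 h, EtOH/H2O distilled out; no acid, no base
Reagents that add atoms: none
Why: Mentzer pyrone synthesis, the acid-free thermal chromone annulation of a phenol with a β-ketoester. At 240 °C 7 loses ethanol to acylketene 9 (transesterification by a phenol enters the same manifold, since aryl β-ketoesters revert to 9), and the ketene carbon acylates a ring carbon of 8 to give 10; the former ester carbon becomes C4 and C4–C4a is formed. A flanking phenolic oxygen of 10 then adds to the aroyl carbonyl in a 6-exo-trig hemiketalisation, and loss of water forms O1–C2 and the C2=C3 bond, closing ring C. No stereocentre is created, because the racemic α-carbon of 7 ends as sp2 C3. Regiochemistry needs no control: the three ring carbons and three oxygens of 8 are equivalent, and either ortho hydroxyl of 10 gives the same product. Chromone-versus-coumarin selectivity rests on the absence of acid: under Pechmann conditions the activated ketone carbon, not the ester carbon, would bond to the ring and the ester would lactonise to a 4-arylcoumarin, a path further disfavoured by the weakly electrophilic α-alkoxy aryl ketone. O-Acylation of 8, of the ring B phenol or of 11 is reversible through 9 at this temperature, whereas C-acylation followed by dehydration is not, so the mixture should funnel to 11; excess 8 and deactivation of ring A by the new C4 carbonyl hold back a second annulation. The benzyl ether is the one group that must survive the heat, hence the short reaction time and the removal of volatiles.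

Step 4
Reactants: 11 3-(benzyloxy)-5,7-dihydroxy-2-(3-hydroxy-4-methoxyphenyl)-4H-chromen-4-one
Product: 12 3-(benzyloxy)-5-hydroxy-2-(3-hydroxy-4-methoxyphenyl)-7-methoxy-4H-chromen-4-one
Conditions: MeI (1.2 equiv), KHCO3 (1.5 equiv), DMF, 40 °C (sealed)
Reagents that add atoms: iodomethane, CI
Why: Williamson O-methylation under acidity control: the 7-OH is a vinylogous carboxylic acid (para to C4=O) and the only hydroxyl that hydrogen carbonate ionises appreciably; the 3'-OH is an ordinary guaiacol-type phenol about two pK units weaker, and the 5-OH is locked in a hydrogen bond to C4=O. KHCO3 is used because a full equivalent of K2CO3 supplies two base equivalents and would begin to ionise the 3'-OH.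

Step 5
Reactants: 12 3-(benzyloxy)-5-hydroxy-2-(3-hydroxy-4-methoxyphenyl)-7-methoxy-4H-chromen-4-one
Product: 13 5-(acetyloxy)-2-[3-(acetyloxy)-4-methoxyphenyl]-3-(benzyloxy)-7-methoxy-4H-chromen-4-one
Conditions: Ac2O (6 equiv), pyridine, DMAP (0.2 equiv), rt to 50 °C
Reagents that add atoms: acetic anhydride, CC(=O)OC(C)=O
Why: Nucleophile-catalysed O-acetylation; DMAP and gentle warming are needed for the chelated 5-OH, while the benzyl and methyl ethers are inert. Acetates survive hydrogenolysis and sulfation and leave by methanolysis, which a sulfate anion tolerates.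

Step 6
Reactants: 13 5-(acetyloxy)-2-[3-(acetyloxy)-4-methoxyphenyl]-3-(benzyloxy)-7-methoxy-4H-chromen-4-one
Product: 14 5-(acetyloxy)-2-[3-(acetyloxy)-4-methoxyphenyl]-3-hydroxy-7-methoxy-4H-chromen-4-one
Conditions: H2 (1 atm), 10% Pd/C, EtOAc–THF (1:1), rt, stopped after one equivalent of H2
Reagents that add atoms: none
Why: Catalytic hydrogenolysis of a benzyl ether; the O3–CH2Ph bond cleaves readily at one atmosphere, aryl acetates are untouched, and the tetrasubstituted vinylogous-ester C2=C3 bond should not be reduced under these conditions.

Step 7
Reactants: 14 5-(acetyloxy)-2-[3-(acetyloxy)-4-methoxyphenyl]-3-hydroxy-7-methoxy-4H-chromen-4-one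
Product: 16 5-hydroxy-2-(3-hydroxy-4-methoxyphenyl)-7-methoxy-4-oxo-4H-chromen-3-yl hydrogen sulfate (ombuin 3-O-sulfate), via diacetyl sulfate 15 (not isolated)
Conditions: SO3·pyridine (5 equiv), pyridine, 45 °C; evaporate; K2CO3 (excess), MeOH, 0 °C to rt; Sephadex LH-20 (potassium salt); Dowex 50W (H+ form), H2O–MeOH, 0 °C, freeze-dry
Reagents that add atoms: sulfur trioxide–pyridine complex, O=S(=O)([O-])[n+]1ccccc1
Why: O-Sulfation of the only free hydroxyl with an amine–sulfur trioxide complex, followed by base-catalysed methanolysis of the two aryl acetates. A sulfate monoester anion is inert to methoxide at room temperature, since S–O cleavage needs acid; cold cation exchange then gives the free-acid form.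

## Compound list

1 | isovanillic acid (3-hydroxy-4-methoxybenzoic acid) | COc1ccc(C(=O)O)cc1O | starting material
2 | tert-butyldimethylsilyl 3-[(tert-butyldimethylsilyl)oxy]-4-methoxybenzoate | COc1ccc(C(=O)O[Si](C)(C)C(C)(C)C)cc1O[Si](C)(C)C(C)(C)C | intermediate (not isolated)
3 | 3-[(tert-butyldimethylsilyl)oxy]-4-methoxybenzoic acid | COc1ccc(C(=O)O)cc1O[Si](C)(C)C(C)(C)C | intermediate
4 | ethyl 2-(benzyloxy)acetate | CCOC(=O)COCc1ccccc1 | starting material
5 | {3-[(tert-butyldimethylsilyl)oxy]-4-methoxyphenyl}(1H-imidazol-1-yl)methanone | COc1ccc(C(=O)n2ccnc2)cc1O[Si](C)(C)C(C)(C)C | intermediate (not isolated)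
6 | ethyl 2-(benzyloxy)-3-{3-[(tert-butyldimethylsilyl)oxy]-4-methoxyphenyl}-3-oxopropanoate (racemic) | CCOC(=O)C(OCc1ccccc1)C(=O)c1ccc(OC)c(O[Si](C)(C)C(C)(C)C)c1 | intermediate (not isolated)
7 | ethyl 2-(benzyloxy)-3-(3-hydroxy-4-methoxyphenyl)-3-oxopropanoate (racemic, enolisable centre) | CCOC(=O)C(OCc1ccccc1)C(=O)c1ccc(OC)c(O)c1 | intermediate
8 | phloroglucinol (benzene-1,3,5-triol) | Oc1cc(O)cc(O)c1 | starting material
9 | 2-(benzyloxy)-3-(3-hydroxy-4-methoxyphenyl)prop-1-ene-1,3-dione (acylketene) | O=C=C(OCc1ccccc1)C(=O)c1ccc(OC)c(O)c1 | intermediate (not isolated)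
10 | 2-(benzyloxy)-1-(3-hydroxy-4-methoxyphenyl)-3-(2,4,6-trihydroxyphenyl)propane-1,3-dione (racemic) | COc1ccc(C(=O)C(OCc2ccccc2)C(=O)c2c(O)cc(O)cc2O)cc1O | intermediate (not isolated)
11 | 3-(benzyloxy)-5,7-dihydroxy-2-(3-hydroxy-4-methoxyphenyl)-4H-chromen-4-one | COc1ccc(-c2oc3cc(O)cc(O)c3c(=O)c2OCc2ccccc2)cc1O | intermediate
12 | 3-(benzyloxy)-5-hydroxy-2-(3-hydroxy-4-methoxyphenyl)-7-methoxy-4H-chromen-4-one | COc1cc(O)c2c(=O)c(OCc3ccccc3)c(-c3ccc(OC)c(O)c3)oc2c1 | intermediate
13 | 5-(acetyloxy)-2-[3-(acetyloxy)-4-methoxyphenyl]-3-(benzyloxy)-7-methoxy-4H-chromen-4-one | COc1cc(OC(C)=O)c2c(=O)c(OCc3ccccc3)c(-c3ccc(OC)c(OC(C)=O)c3)oc2c1 | intermediate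
14 | 5-(acetyloxy)-2-[3-(acetyloxy)-4-methoxyphenyl]-3-hydroxy-7-methoxy-4H-chromen-4-one | COc1cc(OC(C)=O)c2c(=O)c(O)c(-c3ccc(OC)c(OC(C)=O)c3)oc2c1 | intermediate
15 | 5-(acetyloxy)-2-[3-(acetyloxy)-4-methoxyphenyl]-7-methoxy-4-oxo-4H-chromen-3-yl hydrogen sulfate | COc1cc(OC(C)=O)c2c(=O)c(OS(=O)(=O)O)c(-c3ccc(OC)c(OC(C)=O)c3)oc2c1 | intermediate (not isolated)
16 | 5-hydroxy-2-(3-hydroxy-4-methoxyphenyl)-7-methoxy-4-oxo-4H-chromen-3-yl hydrogen sulfate (ombuin 3-O-sulfate) | COc1cc(O)c2c(=O)c(OS(=O)(=O)O)c(-c3ccc(OC)c(O)c3)oc2c1 | target

## Step count and least certain steps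

Total: 7 steps. Longest linear sequence: 7 steps (1 to 16); 4 and 8 are bought and enter at steps 2 and 3.

**Step 3 (key step).** The most likely failure is thermal loss or O-to-C transfer of the benzyl group in the phenolic melt. Sluggish C-acylation by the hindered, disubstituted acylketene could also leave O-acyl oligomers that char before they funnel to product. Fallback: build the flavone without the α-substituent and oxygenate C3 afterwards. It sets out from 3 and 8 and returns at 14.
- Acid 3 is activated to 5 as in step 2 and condensed with the lithium enolate of ethyl acetate (LiN(SiMe3)2, THF, −78 °C) to give ethyl 3-{3-[(tert-butyldimethylsilyl)oxy]-4-methoxyphenyl}-3-oxopropanoate F1.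
- Buffered TBAF gives ethyl 3-(3-hydroxy-4-methoxyphenyl)-3-oxopropanoate F2.
- F2 and 8 under the conditions of step 3, the best-precedented form of this condensation, should give 5,7-dihydroxy-2-(3-hydroxy-4-methoxyphenyl)-4H-chromen-4-one F3.
- Methylation as in step 4 gives 5-hydroxy-2-(3-hydroxy-4-methoxyphenyl)-7-methoxy-4H-chromen-4-one F4.
- Acetylation as in step 5 gives 5-(acetyloxy)-2-[3-(acetyloxy)-4-methoxyphenyl]-7-methoxy-4H-chromen-4-one F5.
- Dimethyldioxirane (acetone–CH2Cl2, 0 °C) epoxidises C2=C3 to 5-(acetyloxy)-2-[3-(acetyloxy)-4-methoxyphenyl]-2,3-epoxy-7-methoxy-2,3-dihydro-4H-chromen-4-one F6, and catalytic p-TsOH isomerises the epoxide to 14.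

**Step 4.** The risk is loss of site selectivity: partial methylation of the 3'-OH once the 7-OH is consumed, or incomplete conversion if hydrogen carbonate ionises the 7-OH too slowly. Fallback: replace acidity control by acyl-transfer control. It sets out from 11 and returns at 13, making step 5 unnecessary.
- Peracetylation (Ac2O, pyridine, DMAP) gives 2-[3-(acetyloxy)-4-methoxyphenyl]-3-(benzyloxy)-4-oxo-4H-chromene-5,7-diyl diacetate F7.
- PhSH/imidazole in N-methylpyrrolidone at 0 °C removes only the most activated 7-acetate to give 5-(acetyloxy)-2-[3-(acetyloxy)-4-methoxyphenyl]-3-(benzyloxy)-7-hydroxy-4H-chromen-4-one F8.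
- Mitsunobu methylation (MeOH, PPh3, diisopropyl azodicarboxylate, THF) of the acidic 7-OH gives 13.

**Step 7.** The risks are incomplete sulfation of the hindered, hydrogen-bonded enol hydroxyl and solvolytic loss of the sulfate during isolation of an ionic product that cannot be chromatographed on silica. Fallback: a masked sulfate. It sets out from 14 and returns at 15.
- 2,2,2-Trichloroethyl chlorosulfate (Et3N, DMAP, THF) gives the neutral diester 5-(acetyloxy)-2-[3-(acetyloxy)-4-methoxyphenyl]-7-methoxy-4-oxo-4H-chromen-3-yl 2,2,2-trichloroethyl sulfate F9, which can be purified on silica.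
- Zn/HCOONH4 in MeOH removes the trichloroethyl group by reductive fragmentation to give 15 as its ammonium salt, and methanolysis as in step 7 leads to 16.

**Step 2.** The risks are proton transfer outrunning acylation, self-condensation of the enolate, 1,2-Wittig rearrangement of the α-benzyloxy enolate if it warms, and retro-Claisen cleavage during the fluoride work-up. Fallback: aldol addition and oxidation in place of acylation. It sets out from 4 and returns at 6.
- The lithium enolate of 4 adds at −78 °C to 3-[(tert-butyldimethylsilyl)oxy]-4-methoxybenzaldehyde F10 (from commercial isovanillin, TBSCl, imidazole) to give ethyl 2-(benzyloxy)-3-{3-[(tert-butyldimethylsilyl)oxy]-4-methoxyphenyl}-3-hydroxypropanoate F11 as a diastereomer mixture.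
- Dess–Martin periodinane (NaHCO3, CH2Cl2) oxidises F11 to 6, which is desilylated to 7 as in step 2.

## Further compounds

F1 | step 3 | ethyl 3-{3-[(tert-butyldimethylsilyl)oxy]-4-methoxyphenyl}-3-oxopropanoate | CCOC(=O)CC(=O)c1ccc(OC)c(O[Si](C)(C)C(C)(C)C)c1
F2 | step 3 | ethyl 3-(3-hydroxy-4-methoxyphenyl)-3-oxopropanoate | CCOC(=O)CC(=O)c1ccc(OC)c(O)c1
F3 | step 3 | 5,7-dihydroxy-2-(3-hydroxy-4-methoxyphenyl)-4H-chromen-4-one (diosmetin) | COc1ccc(-c2cc(=O)c3c(O)cc(O)cc3o2)cc1O
F4 | step 3 | 5-hydroxy-2-(3-hydroxy-4-methoxyphenyl)-7-methoxy-4H-chromen-4-one | COc1cc(O)c2c(=O)cc(-c3ccc(OC)c(O)c3)oc2c1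
F5 | step 3 | 5-(acetyloxy)-2-[3-(acetyloxy)-4-methoxyphenyl]-7-methoxy-4H-chromen-4-one | COc1cc(OC(C)=O)c2c(=O)cc(-c3ccc(OC)c(OC(C)=O)c3)oc2c1
F6 | step 3 | 5-(acetyloxy)-2-[3-(acetyloxy)-4-methoxyphenyl]-2,3-epoxy-7-methoxy-2,3-dihydro-4H-chromen-4-one (racemic, oxirane cis-fused by necessity) | COc1cc(OC(C)=O)c2c(c1)OC1(c3ccc(OC)c(OC(C)=O)c3)OC1C2=O
F7 | step 4 | 2-[3-(acetyloxy)-4-methoxyphenyl]-3-(benzyloxy)-4-oxo-4H-chromene-5,7-diyl diacetate | CC(=O)Oc1cc(OC(C)=O)c2c(=O)c(OCc3ccccc3)c(-c3ccc(OC)c(OC(C)=O)c3)oc2c1
F8 | step 4 | 5-(acetyloxy)-2-[3-(acetyloxy)-4-methoxyphenyl]-3-(benzyloxy)-7-hydroxy-4H-chromen-4-one | CC(=O)Oc1cc(O)cc2oc(-c3ccc(OC)c(OC(C)=O)c3)c(OCc3ccccc3)c(=O)c12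
F9 | step 7 | 5-(acetyloxy)-2-[3-(acetyloxy)-4-methoxyphenyl]-7-methoxy-4-oxo-4H-chromen-3-yl 2,2,2-trichloroethyl sulfate | COc1cc(OC(C)=O)c2c(=O)c(OS(=O)(=O)OCC(Cl)(Cl)Cl)c(-c3ccc(OC)c(OC(C)=O)c3)oc2c1
F10 | step 2 | 3-[(tert-butyldimethylsilyl)oxy]-4-methoxybenzaldehyde | COc1ccc(C=O)cc1O[Si](C)(C)C(C)(C)C
F11 | step 2 | ethyl 2-(benzyloxy)-3-{3-[(tert-butyldimethylsilyl)oxy]-4-methoxyphenyl}-3-hydroxypropanoate (racemic mixture of diastereomers) | CCOC(=O)C(OCc1ccccc1)C(O)c1ccc(OC)c(O[Si](C)(C)C(C)(C)C)c1
A1 | alternative 1 | 1-[3-(benzyloxy)-4-methoxyphenyl]-3-[4-methoxy-2,6-bis(methoxymethoxy)phenyl]-2-(methoxymethoxy)propane-1,3-dione (racemic, enolisable centre) | COCOC(C(=O)c1ccc(OC)c(OCc2ccccc2)c1)C(=O)c1c(OCOC)cc(OC)cc1OCOC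
A2 | alternative 1 | 2-iodo-5-methoxy-1,3-bis(methoxymethoxy)benzene | COCOc1cc(OC)cc(OCOC)c1I
A3 | alternative 1 | 1-[3-(benzyloxy)-4-methoxyphenyl]-2-(methoxymethoxy)ethan-1-one | COCOCC(=O)c1ccc(OC)c(OCc2ccccc2)c1
A4 | alternative 1 | 2-[3-(benzyloxy)-4-methoxyphenyl]-3,5-dihydroxy-7-methoxy-4H-chromen-4-one | COc1cc(O)c2c(=O)c(O)c(-c3ccc(OC)c(OCc4ccccc4)c3)oc2c1
A5 | alternative 2 | rac-(2R,3R)-5-(benzyloxy)-2-[3-(benzyloxy)-4-methoxyphenyl]-7-methoxy-3-(methoxymethoxy)-2,3-dihydro-4H-chromen-4-one (trans, one enantiomer drawn) | COc1cc(OCc2ccccc2)c2c(c1)O[C@H](c1ccc(OC)c(OCc3ccccc3)c1)[C@@H](OCOC)C2=O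
A6 | alternative 2 | 3-(benzyloxy)-5-methoxy-2-(trimethylsilyl)phenyl trifluoromethanesulfonate | COc1cc(OCc2ccccc2)c([Si](C)(C)C)c(OS(=O)(=O)C(F)(F)F)c1
A7 | alternative 2 | (Z)-3-[3-(benzyloxy)-4-methoxyphenyl]-2-(methoxymethoxy)prop-2-enoic acid | COCO/C(=C\c1ccc(OC)c(OCc2ccccc2)c1)C(=O)O
A8 | alternative 3 | 5-(benzyloxy)-2-[3-(benzyloxy)-4-methoxyphenyl]-7-methoxy-3-[2-(trimethylsilyl)ethoxy]-4H-chromen-4-one | COc1cc(OCc2ccccc2)c2c(=O)c(OCC[Si](C)(C)C)c(-c3ccc(OC)c(OCc4ccccc4)c3)oc2c1
A9 | alternative 3 | 2-(benzyloxy)-6-{[3-(benzyloxy)-4-methoxybenzoyl]oxy}-4-methoxybenzoyl chloride | COc1cc(OCc2ccccc2)c(C(=O)Cl)c(OC(=O)c2ccc(OC)c(OCc3ccccc3)c2)c1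
A10 | alternative 3 | triphenyl{[2-(trimethylsilyl)ethoxy]methylidene}phosphorane | C[Si](C)(C)CCOC=P(c1ccccc1)(c1ccccc1)c1ccccc1
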